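**Plan**
- Retrosynthesis: the three phenols are unmasked last. The cis methyl pair on C3/C4 is traced back to a cis-fused γ-lactone (C3–CH2–O–CO–C4), and that to a C3 silyloxymethyl group and a C4 gem-diester.
- The oxolane (O1, C2 with ring A, C3, C4, C5 with ring B) is then cut at O1–C2 and C4–C5. C2–C3–C4 is a cyclopropane with ring A as donor on C2 and two esters as acceptors on C4; O1–C5 is the aldehyde of ring B, which already carries the side chain with ring C.
- Forward: cyclopropane 7 (steps 1–4) and aldehyde 14 (steps 5–8) are made separately. Step 9 joins them and closes the oxolane; lactonisation, decarboxylation, reduction, deoxygenation and debenzylation follow (steps 10–15).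
- Stereochemistry: the side-chain centre comes from ligand control in the CuH addition (step 7). C2 and C3 come from the Z-alkene geometry and the chiral copper catalyst (step 4), C2 entering the ring with inversion. C5 comes from the 2,5-cis ring closure (step 9) and C4 from the cis ring fusion of the lactone (steps 10–11).

Key step: step 9

Assumption: the ligand antipode written in step 7 is taken to give the drawn configuration; the sense of induction must be confirmed on the first batch and the mirror-image ligand used if it is opposite. In step 4 the ligand is used as the enantiomer that delivers the drawn configuration, which must also be confirmed on the first batch.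

Conventions: oxolane numbering O1, C2 (ring A), C3, C4, C5 (ring B) is used for all ring descriptors. ArA = 4-(benzyloxy)phenyl; ArB = 4-(benzyloxy)-3-[(2R)-1-(4-benzyloxyphenyl)propan-2-yl]phenyl.

Step 1
Reactants: 1 1-(benzyloxy)-4-iodobenzene; 2 tert-butyldimethyl(prop-2-yn-1-yloxy)silane
Product: 3 {[3-(4-benzyloxyphenyl)prop-2-yn-1-yl]oxy}(tert-butyl)dimethylsilane
Conditions: PdCl2(PPh3)2 (2 mol %), CuI (4 mol %), Et3N, THF, rt
Reagents that add atoms: none
Why: Sonogashira coupling of an aryl iodide with a terminal alkyne runs at room temperature and leaves the silyl and benzyl ethers untouched.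

Step 2
Reactants: 3 {[3-(4-benzyloxyphenyl)prop-2-yn-1-yl]oxy}(tert-butyl)dimethylsilane
Product: 4 (Z)-{[3-(4-benzyloxyphenyl)prop-2-en-1-yl]oxy}(tert-butyl)dimethylsilane
Conditions: H2 (1 atm), Pd/CaCO3 poisoned with Pb(OAc)2 (Lindlar catalyst), quinoline, EtOAc, rt
Reagents that add atoms: none
Why: Lindlar semi-hydrogenation adds H2 syn on the poisoned palladium surface and should stop at the Z-alkene without cleaving the aryl benzyl ether; this geometry later places ring A and the CH2O group cis on the cyclopropane.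

Step 3
Reactants: 5 dimethyl malonate
Product: 6 bis(methoxycarbonyl)(phenyliodonio)methanide (phenyliodonium ylide of dimethyl malonate)
Conditions: PhI(OAc)2, KOH, MeCN, 0 °C
Reagents that add atoms: (diacetoxyiodo)benzene, CC(=O)OI(OC(C)=O)c1ccccc1
Why: Condensation of the malonate anion with the hypervalent iodine diacetate (iodonium ylide formation) is a standard preparation of this carbene precursor, which is stored cold and used soon.

Step 4
Reactants: 4 (Z)-{[3-(4-benzyloxyphenyl)prop-2-en-1-yl]oxy}(tert-butyl)dimethylsilane; 6 bis(methoxycarbonyl)(phenyliodonio)methanide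
Product: 7 dimethyl (2R,3R)-2-ArA-3-{[(tert-butyldimethylsilyl)oxy]methyl}cyclopropane-1,1-dicarboxylate (ArA and CH2OSi cis)
Conditions: Cu(MeCN)4PF6 (10 mol %), the appropriate enantiomer of a side-arm bis(oxazoline) ligand (12 mol %), 4 Å MS, toluene, 0 °C
Reagents that add atoms: none
Why: Copper-carbene cyclopropanation with an iodonium ylide is concerted and stereospecific, so the Z-alkene should give the cis cyclopropane while the chiral bis(oxazoline) pocket selects the alkene face and sets both centres as (2R,3R); the bulky silyl ether is a poor ylide-forming donor and should not divert the carbene.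

Step 5
Reactants: 8 4-(benzyloxy)-3-bromobenzaldehyde
Product: 9 2-[4-(benzyloxy)-3-bromophenyl]-1,3-dioxolane
Conditions: HOCH2CH2OH, p-TsOH (cat.), toluene, reflux (Dean–Stark)
Reagents that add atoms: ethane-1,2-diol, OCCO
Why: Acid-catalysed acetalisation with azeotropic removal of water masks the aldehyde against the hydride and silanolate used in step 7.

Step 6
Reactants: 9 2-[4-(benzyloxy)-3-bromophenyl]-1,3-dioxolane; 10 4,4,5,5-tetramethyl-2-(prop-1-en-2-yl)-1,3,2-dioxaborolane
Product: 11 2-[4-(benzyloxy)-3-(prop-1-en-2-yl)phenyl]-1,3-dioxolane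
Conditions: Pd(dppf)Cl2 (3 mol %), K2CO3, 1,4-dioxane/H2O, 85 °C
Reagents that add atoms: none
Why: Suzuki–Miyaura coupling of the aryl bromide with the alkenyl boronate installs the 2-propenyl group under basic conditions that the acetal tolerates.

Step 7
Reactants: 11 2-[4-(benzyloxy)-3-(prop-1-en-2-yl)phenyl]-1,3-dioxolane; 12 1-(benzyloxy)-4-bromobenzene
Product: 13 2-{4-(benzyloxy)-3-[(2R)-1-(4-benzyloxyphenyl)propan-2-yl]phenyl}-1,3-dioxolane
Conditions: Cu(OAc)2 (5 mol %), (R)-DTBM-SEGPHOS (5.5 mol %), [Pd(cinnamyl)Cl]2 (2 mol %), BrettPhos (4.4 mol %), MePh2SiH, NaOSiMe3, THF, 40 °C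
Reagents that add atoms: none
Why: In this dual CuH/Pd anti-Markovnikov hydroarylation the ligated copper hydride adds across the 1,1-disubstituted alkene with copper on the terminal carbon, the ligand choosing the face and setting the (R) centre, and the primary alkylcopper then transmetalates to the arylpalladium bromide from 12 before reductive elimination.

Step 8
Reactants: 13 2-{4-(benzyloxy)-3-[(2R)-1-(4-benzyloxyphenyl)propan-2-yl]phenyl}-1,3-dioxolane
Product: 14 4-(benzyloxy)-3-[(2R)-1-(4-benzyloxyphenyl)propan-2-yl]benzaldehyde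
Conditions: 1 M aq HCl, THF, rt
Reagents that add atoms: water, O
Why: Acetal hydrolysis of an electron-rich aryl dioxolane is fast in dilute acid and cannot touch the non-enolisable side-chain stereocentre or the benzyl ethers.

Step 9
Reactants: 7 dimethyl (2R,3R)-2-ArA-3-{[(tert-butyldimethylsilyl)oxy]methyl}cyclopropane-1,1-dicarboxylate; 14 4-(benzyloxy)-3-[(2R)-1-(4-benzyloxyphenyl)propan-2-yl]benzaldehyde
Product: 15 dimethyl (2S,3R,5S)-2-ArA-5-ArB-3-{[(tert-butyldimethylsilyl)oxy]methyl}oxolane-4,4-dicarboxylate (2,3-trans and 2,5-cis)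
Conditions: Sn(OTf)2 (10 mol %), CH2Cl2, −20 → 0 °C, 7 in slight excess
Reagents that add atoms: none
Why: Sn(OTf)2 chelates the geminal diester of 7 and polarises the bond between the benzylic carbon (future C2) and the malonate carbon (future C4); the carbonyl oxygen of 14 attacks the benzylic carbon from the side opposite the departing malonate carbon (SN2-like, O1–C2), which inverts C2 and turns the cis ArA/CH2OSi pair into the 2,3-trans pair while C3 is carried over unchanged. The tin-bound malonate then adds to the oxocarbenium carbon (C4–C5), an aldol-type 5-endo-trig closure of the oxolane that is feasible because the electrophile is a cation held next to the nucleophile in a tight ion pair. The closest known reaction type is the Lewis-acid-catalysed formal [3+2] cycloaddition of 2-aryl cyclopropane-1,1-diesters, 2,3-disubstituted ones included, with aldehydes to give 2,5-cis-tetrahydrofurans. C2 is controlled by the configuration of 7 through inversion, and C5 by an envelope transition state with both aryl groups pseudo-equatorial, which gives the 2,5-cis ring. The step needs stereospecific capture to outrun ionisation of 7 to a free benzylic cation, which would scramble C2 and the cis relationship; the electron-rich, nucleophilic aldehyde, the low temperature, the mild catalyst and the inductively withdrawing, non-participating silyloxymethyl group on C3 all work in that direction.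

Step 10
Reactants: 15 dimethyl (2S,3R,5S)-2-ArA-5-ArB-3-{[(tert-butyldimethylsilyl)oxy]methyl}oxolane-4,4-dicarboxylate
Product: 17 cis-fused lactone ester (2S,3R,4R,5S) in which the C3 CH2O and the C4 carbonyl on its face form a γ-lactone and the other C4 CO2Me remains, via hydroxymethyl diester 16 (not isolated)
Conditions: Bu4NF, THF, 0 °C → rt
Reagents that add atoms: none
Why: Fluoride cleaves the Si–O bond (desilylation) and the freed primary alkoxide closes a γ-lactone by acyl substitution on the one C4 ester that lies on its own face, which makes C4 a defined stereocentre with the lactone carbonyl cis to the C3 CH2O group.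

Step 11
Reactants: 17 cis-fused lactone ester
Product: 18 cis-fused lactone (2S,3R,4R,5R) with C3–H and C4–H on the face of the two aryl groups
Conditions: LiCl, H2O, DMSO, 140 °C
Reagents that add atoms: none
Why: In this Krapcho dealkoxycarbonylation chloride demethylates the remaining ester, CO2 is lost and the lactone enolate is protonated, and because only the cis-fused bicyclic lactone is free of strain the new C4–H ends on the face of C3–H, which fixes the 3,4-cis relationship without relying on an equilibration.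

Step 12
Reactants: 18 cis-fused lactone
Product: 19 [(2S,3R,4S,5R)-2-ArA-5-ArB-oxolane-3,4-diyl]dimethanol
Conditions: LiAlH4, THF, 0 °C → rt
Reagents that add atoms: none
Why: Hydride reduction of the lactone gives the 3,4-cis diol without touching a stereocentre or the benzyl ethers.

Step 13
Reactants: 19 [(2S,3R,4S,5R)-2-ArA-5-ArB-oxolane-3,4-diyl]dimethanol
Product: 20 the corresponding bis(methanesulfonate) (2S,3R,4S,5R)
Conditions: MsCl, Et3N, CH2Cl2, −10 °C
Reagents that add atoms: methanesulfonyl chloride, CS(=O)(=O)Cl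
Why: Mesylation through the sulfene is fast at low temperature, so both primary alcohols should be sulfonylated before a mono-mesylate can cyclise to the bicyclic ether.

Step 14
Reactants: 20 bis(methanesulfonate)
Product: 21 (2S,3S,4R,5R)-2-ArA-5-ArB-3,4-dimethyloxolane
Conditions: LiBHEt3, THF, 0 °C → rt
Reagents that add atoms: none
Why: SN2 displacement of both primary mesylates by the strongly nucleophilic triethylborohydride (reductive deoxygenation) gives the two methyl groups, as in the classical diol-to-dimethyl sequence of oxolane lignans.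

Step 15
Reactants: 21 (2S,3S,4R,5R)-2-ArA-5-ArB-3,4-dimethyloxolane
Product: 22 4-[(2S,3S,4R,5R)-5-{4-hydroxy-3-[(2R)-1-(4-hydroxyphenyl)propan-2-yl]phenyl}-3,4-dimethyloxolan-2-yl]phenol
Conditions: H2 (1 atm), Pd/C, EtOAc/EtOH, rt
Reagents that add atoms: none
Why: Hydrogenolysis of the three aryl benzyl ethers over Pd/C under neutral, mild conditions should free the phenols before the benzylic C–O bonds of the oxolane are attacked, as is usual for 2,5-diaryloxolanes.

**Compound list**
1 | 1-(benzyloxy)-4-iodobenzene | Ic1ccc(OCc2ccccc2)cc1 | starting material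
2 | tert-butyldimethyl(prop-2-yn-1-yloxy)silane | C#CCO[Si](C)(C)C(C)(C)C | starting material
3 | {[3-(4-benzyloxyphenyl)prop-2-yn-1-yl]oxy}(tert-butyl)dimethylsilane | CC(C)(C)[Si](C)(C)OCC#Cc1ccc(OCc2ccccc2)cc1 | intermediate
4 | (Z)-{[3-(4-benzyloxyphenyl)prop-2-en-1-yl]oxy}(tert-butyl)dimethylsilane | CC(C)(C)[Si](C)(C)OC/C=C\c1ccc(OCc2ccccc2)cc1 | intermediate
5 | dimethyl malonate | COC(=O)CC(=O)OC | starting material
6 | bis(methoxycarbonyl)(phenyliodonio)methanide | COC(=O)[C-](C(=O)OC)[I+]c1ccccc1 | intermediate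
7 | dimethyl (2R,3R)-2-[4-(benzyloxy)phenyl]-3-{[(tert-butyldimethylsilyl)oxy]methyl}cyclopropane-1,1-dicarboxylate, aryl and CH2OSi cis | COC(=O)C1(C(=O)OC)[C@H](CO[Si](C)(C)C(C)(C)C)[C@@H]1c1ccc(OCc2ccccc2)cc1 | intermediate
8 | 4-(benzyloxy)-3-bromobenzaldehyde | O=Cc1ccc(OCc2ccccc2)c(Br)c1 | starting material
9 | 2-[4-(benzyloxy)-3-bromophenyl]-1,3-dioxolane | O1CCOC1c1ccc(OCc2ccccc2)c(Br)c1 | intermediate
10 | 4,4,5,5-tetramethyl-2-(prop-1-en-2-yl)-1,3,2-dioxaborolane | CC(=C)B1OC(C)(C)C(C)(C)O1 | starting material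
11 | 2-[4-(benzyloxy)-3-(prop-1-en-2-yl)phenyl]-1,3-dioxolane | O1CCOC1c1ccc(OCc2ccccc2)c(C(C)=C)c1 | intermediate
12 | 1-(benzyloxy)-4-bromobenzene | Brc1ccc(OCc2ccccc2)cc1 | starting material
13 | 2-{4-(benzyloxy)-3-[(2R)-1-(4-benzyloxyphenyl)propan-2-yl]phenyl}-1,3-dioxolane | O1CCOC1c1ccc(OCc2ccccc2)c([C@H](C)Cc2ccc(OCc3ccccc3)cc2)c1 | intermediate
14 | 4-(benzyloxy)-3-[(2R)-1-(4-benzyloxyphenyl)propan-2-yl]benzaldehyde | O=Cc1ccc(OCc2ccccc2)c([C@H](C)Cc2ccc(OCc3ccccc3)cc2)c1 | intermediate
15 | dimethyl (2S,3R,5S)-2-ArA-5-ArB-3-{[(tert-butyldimethylsilyl)oxy]methyl}oxolane-4,4-dicarboxylate | COC(=O)C1(C(=O)OC)[C@H](CO[Si](C)(C)C(C)(C)C)[C@@H](c2ccc(OCc3ccccc3)cc2)O[C@H]1c1ccc(OCc2ccccc2)c([C@H](C)Cc2ccc(OCc3ccccc3)cc2)c1 | intermediate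
16 | dimethyl (2S,3R,5S)-2-ArA-5-ArB-3-(hydroxymethyl)oxolane-4,4-dicarboxylate (not isolated) | COC(=O)C1(C(=O)OC)[C@H](CO)[C@@H](c2ccc(OCc3ccccc3)cc2)O[C@H]1c1ccc(OCc2ccccc2)c([C@H](C)Cc2ccc(OCc3ccccc3)cc2)c1 | intermediate
17 | cis-fused lactone ester (2S,3R,4R,5S): methyl 4-oxotetrahydro-1H,3H-furo[3,4-c]furan-3a-carboxylate core, 1-aryl = ArA, 3-aryl = ArB, ester on the face of the aryl groups | COC(=O)[C@@]12C(=O)OC[C@@H]1[C@@H](c3ccc(OCc4ccccc4)cc3)O[C@H]2c1ccc(OCc2ccccc2)c([C@H](C)Cc2ccc(OCc3ccccc3)cc2)c1 | intermediate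
18 | cis-fused lactone (2S,3R,4R,5R): tetrahydro-1H,3H-furo[3,4-c]furan-4-one core, 1-aryl = ArA, 3-aryl = ArB | O=C1OC[C@H]2[C@@H]1[C@H](c1ccc(OCc3ccccc3)c([C@H](C)Cc3ccc(OCc4ccccc4)cc3)c1)O[C@@H]2c1ccc(OCc2ccccc2)cc1 | intermediate
19 | [(2S,3R,4S,5R)-2-ArA-5-ArB-oxolane-3,4-diyl]dimethanol | OC[C@@H]1[C@H](CO)[C@@H](c2ccc(OCc3ccccc3)cc2)O[C@H]1c1ccc(OCc2ccccc2)c([C@H](C)Cc2ccc(OCc3ccccc3)cc2)c1 | intermediate
20 | [(2S,3R,4S,5R)-2-ArA-5-ArB-oxolane-3,4-diyl]bis(methylene) dimethanesulfonate | CS(=O)(=O)OC[C@@H]1[C@H](COS(C)(=O)=O)[C@@H](c2ccc(OCc3ccccc3)cc2)O[C@H]1c1ccc(OCc2ccccc2)c([C@H](C)Cc2ccc(OCc3ccccc3)cc2)c1 | intermediate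
21 | (2S,3S,4R,5R)-2-ArA-5-ArB-3,4-dimethyloxolane | C[C@@H]1[C@H](C)[C@@H](c2ccc(OCc3ccccc3)cc2)O[C@H]1c1ccc(OCc2ccccc2)c([C@H](C)Cc2ccc(OCc3ccccc3)cc2)c1 | intermediate
22 | 4-[(2S,3S,4R,5R)-5-{4-hydroxy-3-[(2R)-1-(4-hydroxyphenyl)propan-2-yl]phenyl}-3,4-dimethyloxolan-2-yl]phenol | C[C@@H]1[C@H](C)[C@@H](c2ccc(O)cc2)O[C@H]1c1ccc(O)c([C@H](C)Cc2ccc(O)cc2)c1 | target

**Totals**
Total step count: 15. Longest linear sequence: 11 steps (steps 5–15).

**Steps most likely to fail**

Step 4. The chiral copper catalyst may discriminate poorly between the faces of this Z-allylic silyl ether, or the electron-rich alkene may add stepwise and lose part of its cis geometry. The fallback secures the absolute configuration by separation instead of catalyst control. It sets out from 4 and 6: cyclopropanation with achiral Rh2(esp)2 in CH2Cl2, which is stereospecific for malonate carbenes, should give 7 together with its mirror image, dimethyl (2S,3S)-2-[4-(benzyloxy)phenyl]-3-{[(tert-butyldimethylsilyl)oxy]methyl}cyclopropane-1,1-dicarboxylate F1. Preparative chromatography on a chiral stationary phase removes F1 and the route is rejoined at 7.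

Step 9. With the strongly donating 4-benzyloxyphenyl group the cyclopropane may ionise to a free benzylic zwitterion faster than the aldehyde captures it, which would erode the diastereomeric purity and the 2,3-trans relationship. The fallback lowers the donor strength of ring A for the ring-forming step only. It sets out from 2: Sonogashira coupling with 4-iodophenyl acetate F2 gives the alkyne acetate F3, Lindlar reduction gives the Z-alkene acetate F4, and cyclopropanation with 6 as in step 4 gives the acetoxyphenyl cyclopropane F5. Its reaction with 14 under Sn(OTf)2 at room temperature should follow the tight SN2-like path, since a 4-acetoxyphenyl group stabilises a benzylic cation hardly better than phenyl, and give the acetoxyphenyl oxolane diester F6. Methanolysis of the aryl acetate (K2CO3, MeOH) to the phenol F7 and benzylation (BnBr, K2CO3, DMF) rejoin the route at 15.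

Step 7. The copper and palladium cycles may fall out of step on this ortho-substituted alkene, so that the alkylcopper is protonated (simple alkene reduction) or the aryl bromide is reduced before the two meet. The fallback separates the two metal-catalysed events. It sets out from 11: hydroboration with pinacolborane catalysed by CuCl, (R)-DTBM-SEGPHOS and KOtBu in THF, a known enantioselective reaction of 2-aryl propenes, should give the boronate F8. Suzuki–Miyaura coupling of F8 with 12 (Pd(OAc)2, RuPhos, K3PO4, toluene/H2O, 90 °C) rejoins the route at 13.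

**Further compounds**
F1 | step 4 | dimethyl (2S,3S)-2-[4-(benzyloxy)phenyl]-3-{[(tert-butyldimethylsilyl)oxy]methyl}cyclopropane-1,1-dicarboxylate | COC(=O)C1(C(=O)OC)[C@@H](CO[Si](C)(C)C(C)(C)C)[C@H]1c1ccc(OCc2ccccc2)cc1
F2 | step 9 | 4-iodophenyl acetate | CC(=O)Oc1ccc(I)cc1
F3 | step 9 | 4-{3-[(tert-butyldimethylsilyl)oxy]prop-1-yn-1-yl}phenyl acetate | CC(=O)Oc1ccc(C#CCO[Si](C)(C)C(C)(C)C)cc1
F4 | step 9 | (Z)-4-{3-[(tert-butyldimethylsilyl)oxy]prop-1-en-1-yl}phenyl acetate | CC(=O)Oc1ccc(/C=C\CO[Si](C)(C)C(C)(C)C)cc1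
F5 | step 9 | dimethyl (2R,3R)-2-(4-acetoxyphenyl)-3-{[(tert-butyldimethylsilyl)oxy]methyl}cyclopropane-1,1-dicarboxylate | COC(=O)C1(C(=O)OC)[C@H](CO[Si](C)(C)C(C)(C)C)[C@@H]1c1ccc(OC(C)=O)cc1
F6 | step 9 | dimethyl (2S,3R,5S)-2-(4-acetoxyphenyl)-5-ArB-3-{[(tert-butyldimethylsilyl)oxy]methyl}oxolane-4,4-dicarboxylate | COC(=O)C1(C(=O)OC)[C@H](CO[Si](C)(C)C(C)(C)C)[C@@H](c2ccc(OC(C)=O)cc2)O[C@H]1c1ccc(OCc2ccccc2)c([C@H](C)Cc2ccc(OCc3ccccc3)cc2)c1
F7 | step 9 | dimethyl (2S,3R,5S)-2-(4-hydroxyphenyl)-5-ArB-3-{[(tert-butyldimethylsilyl)oxy]methyl}oxolane-4,4-dicarboxylate | COC(=O)C1(C(=O)OC)[C@H](CO[Si](C)(C)C(C)(C)C)[C@@H](c2ccc(O)cc2)O[C@H]1c1ccc(OCc2ccccc2)c([C@H](C)Cc2ccc(OCc3ccccc3)cc2)c1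
F8 | step 7 | 2-{4-(benzyloxy)-3-[(2R)-1-(4,4,5,5-tetramethyl-1,3,2-dioxaborolan-2-yl)propan-2-yl]phenyl}-1,3-dioxolane | O1CCOC1c1ccc(OCc2ccccc2)c([C@H](C)CB2OC(C)(C)C(C)(C)O2)c1
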